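## Retrosynthetic overview

1. Feature: ring A (C1–C5, C10) carries oxygen at C3, the gem-dimethyl carbon C4 and the quaternary C10–CH3. This is the retron of a 4-methyl-Δ4-3-octalone. Ring B needs oxygen at C7 to develop C7=C8, the C8 methyl and the C9 chain.
2. The two ester C–O bonds are cut last (C3 hydrogen malonate from Meldrum's acid, C15 (S)-3-methylpentanoate), which leaves the 7,13E-diene-3,15-diol. C13=C14–C15 comes from a terminal alkyne (methylalumination, CH2O), and C12–C13 from a C12 iodide and acetylide.
3. C9–C11 is made by Johnson–Claisen rearrangement of a 7-hydroxy-8-methyl-Δ8 alkene, which moves chirality from C7 to C9. That alcohol comes from a C7 ketone.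
4. The C7 ketone comes from a C7 isopropenyl group (ozonolysis, Baeyer–Villiger). The axial C3–OH, the second C4 methyl and H5 come from 10-epi-α-cyperone.
5. Ring order: ring B is the carvone ring. Ring A is closed on it by Robinson annulation of dihydrocarvone with ethyl vinyl ketone (C1–C10, then C4=C5), and the isopropenyl centre fixes C10.

Key step: step 2

Remark: the SMILES is read as a labdane of the enantio series, (3S,5S,9R,10S), 13E, (S) in the acyl group; labdane numbering is used for all bicyclic compounds, α/β mean the faces as drawn with ring A at the left (C10–CH3 and C9–C11 α, H5, H9 and the axial C3–O β), TBS = tert-butyldimethylsilyl, and (S)-3-methylpentanoic acid is taken as a purchasable single enantiomer.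

## Route

Step 1
Reactants: 1 (R)-(−)-carvone
Product: 2 (2R,5R)-dihydrocarvone (trans-2-methyl-5-isopropenylcyclohexanone; the minor 2S epimer is carried along)
Conditions: Zn dust, KOH, EtOH–H2O, reflux
Reagents that add atoms: none
Why: Dissolving-metal conjugate reduction saturates only the conjugated C=C, leaves the isolated isopropenyl group and C5 untouched, and base equilibration favours the trans epimer, whose C2 configuration is erased in step 2 anyway.

Step 2
Reactants: 2 (2R,5R)-dihydrocarvone; 3 ethyl vinyl ketone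
Product: 6 (−)-10-epi-α-cyperone ((4aR,7R); C10 methyl α trans to the 7β-isopropenyl group), via Michael diketone 4 (not isolated), via bicyclic ketol 5 (not isolated)
Conditions: 3 (1.2 equiv, slow addition), KOH (0.3 equiv), EtOH, −10 to 0 °C then rt; then 10% aq KOH, reflux
Reagents that add atoms: ethyl vinyl ketone (3), CCC(=O)C=C
Why: This is a Robinson annulation, the closest known case being the hydroxide-mediated annulation of 2-alkylcyclohexanones with alkyl vinyl ketones: reversible deprotonation of 2 in EtOH funnels both C2 epimers into the more substituted enolate, whose C10 adds to the β-carbon of 3 (new bond C1–C10) to give diketone 4. Proton transfer gives the C4 enolate of the ethyl ketone, which closes ring A on the ring carbonyl C5 by a 6-(enolendo)-exo-trig aldol addition (ketol 5), and E1cB loss of water at reflux leaves the tetrasubstituted C4=C5 enone. C10 is the only new stereocentre that is kept, and it is controlled by the C7 centre from carvone: the enolate half-chair holds the isopropenyl group equatorial and 3 approaches axially through a chair-like transition state, so C1 ends cis and the C10 methyl trans to isopropenyl, as the target requires. The step needs regioselectivity (C10 over C6), secured by equilibrating protic conditions that favour the tetrasubstituted enolate, and facial selectivity, secured by this 1,4-relay, with the minor C10 epimer expected to be removable by chromatography of 6. Low temperature and slow addition of 3 hold back its polymerisation and double Michael addition.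

Step 3
Reactants: 6 (−)-10-epi-α-cyperone; 7 iodomethane
Product: 9 7β-isopropenyl-4,4,10α-trimethyl-trans-decalin-3-one (H5 β), via lithium C3 enolate 8 (not isolated)
Conditions: Li (2.1 equiv), t-BuOH (1.0 equiv), NH3(l)–THF, −78 to −33 °C; then MeI, −33 °C to rt
Reagents that add atoms: iodomethane (7), CI
Why: In this Stork reductive alkylation, two-electron reduction and protonation of C5 through the stereoelectronically preferred trans-fused transition state place H5 anti to the C10 methyl, and the regiodefined C3=C4 enolate 8 is C-methylated at C4 (afterwards non-stereogenic) while the unconjugated isopropenyl group is not reduced.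

Step 4
Reactants: 9 7β-isopropenyl-4,4,10α-trimethyl-trans-decalin-3-one
Product: 10 7β-isopropenyl-4,4,10α-trimethyl-trans-decalin-3β-ol (axial OH, trans to the C10 methyl)
Conditions: LiBH(s-Bu)3, THF, −78 to 0 °C; then NaOH, H2O2, 0 °C
Reagents that add atoms: none
Why: In this bulky trialkylborohydride reduction the reagent avoids the axial trajectory past the axial H1 and H5 and attacks C3 equatorially from the α face, which sets the axial 3β (3S) alcohol.

Step 5
Reactants: 10 7β-isopropenyl-4,4,10α-trimethyl-trans-decalin-3β-ol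
Product: 11 3β-(TBSO)-7β-isopropenyl-4,4,10α-trimethyl-trans-decalin
Conditions: TBSOTf, 2,6-lutidine, CH2Cl2, 0 °C to rt
Reagents that add atoms: tert-butyldimethylsilyl triflate, CC(C)(C)[Si](C)(C)OS(=O)(=O)C(F)(F)F
Why: Silylation with the silyl triflate is reactive enough for the hindered axial neopentyl-type alcohol, and the buffered medium leaves the alkene and all stereocentres alone.

Step 6
Reactants: 11 3β-(TBSO)-7β-isopropenyl-4,4,10α-trimethyl-trans-decalin
Product: 13 7β-acetyl-3β-(TBSO)-4,4,10α-trimethyl-trans-decalin, via secondary ozonide 12 (not isolated)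
Conditions: O3, CH2Cl2, −78 °C; then Me2S, −78 °C to rt
Reagents that add atoms: ozone, [O-][O+]=O
Why: Ozonolysis (Criegee mechanism) cleaves the only C=C of the molecule, and reductive work-up gives the methyl ketone, whose possible epimerisation at C7 is of no consequence.

Step 7
Reactants: 13 7β-acetyl-3β-(TBSO)-4,4,10α-trimethyl-trans-decalin
Product: 14 3β-(TBSO)-4,4,10α-trimethyl-trans-decalin-7β-yl acetate
Conditions: mCPBA, CH2Cl2, rt to 40 °C
Reagents that add atoms: 3-chloroperbenzoic acid, OOC(=O)c1cccc(Cl)c1
Why: In this Baeyer–Villiger oxidation the secondary C7 migrates in preference to methyl with retention, and no alkene is present to compete for the peracid.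

Step 8
Reactants: 14 3β-(TBSO)-4,4,10α-trimethyl-trans-decalin-7β-yl acetate
Product: 15 3β-(TBSO)-4,4,10α-trimethyl-trans-decalin-7β-ol
Conditions: K2CO3 (cat.), MeOH, rt
Reagents that add atoms: none
Why: Base-catalysed transesterification removes the acetate, and the hindered silyl ether is inert to methanolic carbonate.

Step 9
Reactants: 15 3β-(TBSO)-4,4,10α-trimethyl-trans-decalin-7β-ol
Product: 16 3β-(TBSO)-4,4,10α-trimethyl-trans-decalin-7-one
Conditions: Pr4N[RuO4] (cat.), NMO, 4 Å molecular sieves, CH2Cl2, rt
Reagents that add atoms: none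
Why: Ley–Griffith oxidation converts the only free alcohol into the C7 ketone under neutral conditions, which completes the excision of the isopropenyl group.

Step 10
Reactants: 16 3β-(TBSO)-4,4,10α-trimethyl-trans-decalin-7-one
Product: 18 3β-(TBSO)-4,4,10α-trimethyl-trans-octal-8-en-7-one (C8=C9 enone), via lithium C7 enolate 17 (not isolated)
Conditions: LiN(i-Pr)2, THF, −78 °C; then PhS(Cl)=N-t-Bu, −78 °C
Reagents that add atoms: none
Why: In this Mukaiyama dehydrogenation, kinetic deprotonation takes the axial H8 because the axial H6 is shielded by both the axial C4 and the C10 methyl groups, and the S-bound enolate adduct undergoes syn elimination to the C8=C9 enone.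

Step 11
Reactants: 18 3β-(TBSO)-4,4,10α-trimethyl-trans-octal-8-en-7-one
Product: 19 8-iodo-3β-(TBSO)-4,4,10α-trimethyl-trans-octal-8-en-7-one
Conditions: I2, pyridine–CH2Cl2, 0 °C to rt
Reagents that add atoms: iodine, II
Why: Johnson α-iodination (pyridine addition at C9, iodination of the enolate at C8, elimination) is established for enones whose β-carbon adjoins a quaternary centre, such as 4,4-dimethylcyclohexenone.

Step 12
Reactants: 19 8-iodo-3β-(TBSO)-4,4,10α-trimethyl-trans-octal-8-en-7-one
Product: 20 3β-(TBSO)-4,4,8,10α-tetramethyl-trans-octal-8-en-7-one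
Conditions: Me4Sn, Pd2(dba)3 (cat.), AsPh3, NMP, 80 °C
Reagents that add atoms: tetramethylstannane, C[Sn](C)(C)C
Why: In this Stille coupling, oxidative addition of zerovalent palladium into the C8–I bond, methyl transfer from tin and reductive elimination place C17 on C8 with no regiochemical ambiguity.

Step 13
Reactants: 20 3β-(TBSO)-4,4,8,10α-tetramethyl-trans-octal-8-en-7-one
Product: 21 3β-(TBSO)-4,4,8,10α-tetramethyl-trans-octal-8-en-7α-ol (pseudoequatorial OH, cis to the C10 methyl)
Conditions: NaBH4, CeCl3·7H2O, MeOH, −78 to 0 °C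
Reagents that add atoms: none
Why: Luche reduction is 1,2-selective, and hydride enters axially from the β face opposite the C10 methyl, as with 5α-1-en-3-one steroids, which sets the 7α alcohol.

Step 14
Reactants: 21 3β-(TBSO)-4,4,8,10α-tetramethyl-trans-octal-8-en-7α-ol; 22 triethyl orthoacetate
Product: 25 ethyl 3β-(TBSO)-13,14,15,16-tetranorlabd-7-en-12-oate (5β,9β-H; 10α-CH3; C9–C11 α), via mixed orthoester 23 (not isolated), via ketene acetal 24 (not isolated)
Conditions: MeC(OEt)3 (excess), EtCO2H (cat.), 140 °C, EtOH distilled off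
Reagents that add atoms: triethyl orthoacetate (22), CC(OCC)(OCC)OCC
Why: In this Johnson–Claisen rearrangement, acid-catalysed exchange and loss of EtOH give ketene acetal 24, whose [3,3] shift is suprafacial over C7–C8–C9, so the α C7–O bond is exchanged for the α C9–C11 bond (cis to the C10 methyl, 9R) and the alkene moves to C7=C8, as in the known transfer from pseudoequatorial steroidal allylic alcohols to the carbon next to C10.

Step 15
Reactants: 25 ethyl 3β-(TBSO)-13,14,15,16-tetranorlabd-7-en-12-oate
Product: 26 3β-(TBSO)-13,14,15,16-tetranorlabd-7-en-12-ol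
Conditions: LiAlH4, Et2O, 0 °C
Reagents that add atoms: none
Why: Hydride reduction of the ester to the primary alcohol leaves the trisubstituted alkene, the silyl ether and the non-epimerisable C9 untouched.

Step 16
Reactants: 26 3β-(TBSO)-13,14,15,16-tetranorlabd-7-en-12-ol
Product: 27 12-iodo-3β-(TBSO)-13,14,15,16-tetranorlabd-7-ene
Conditions: I2, PPh3, imidazole, CH2Cl2, 0 °C to rt
Reagents that add atoms: iodine, II
Why: Appel-type iodination proceeds by SN2 displacement of the alkoxyphosphonium ion at the unhindered primary C12 under nearly neutral conditions.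

Step 17
Reactants: 27 12-iodo-3β-(TBSO)-13,14,15,16-tetranorlabd-7-ene
Product: 28 3β-(TBSO)-15,16-dinorlabd-7-en-13-yne (terminal alkyne C13≡C14)
Conditions: LiC≡CH·H2NCH2CH2NH2, DMSO–THF, 0 °C to rt
Reagents that add atoms: lithium acetylide ethylenediamine complex, [Li]C#C.NCCN
Why: SN2 alkylation of acetylide by a primary iodide in a dipolar aprotic medium forms C12–C13, and the leaving group sits two carbons from the ring, so substitution should outrun elimination.

Step 18
Reactants: 28 3β-(TBSO)-15,16-dinorlabd-7-en-13-yne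
Product: 31 3β-(TBSO)-labda-7,13E-dien-15-ol, via vinylalane 29 (not isolated), via lithium alanate 30 (not isolated)
Conditions: Me3Al, Cp2ZrCl2 (cat.), CH2Cl2, 0 °C to rt; volatiles removed, THF, n-BuLi, −78 to 0 °C; (CH2O)n, rt; aq work-up
Reagents that add atoms: trimethylaluminium, C[Al](C)C; paraformaldehyde (as formaldehyde), C=O
Why: Negishi zirconium-catalysed carboalumination adds CH3 (to C13) and Al (to C14) syn, which fixes the 13E geometry, and the more nucleophilic alanate 30 is hydroxymethylated with retention, the trisubstituted ring alkene being inert.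

Step 19
Reactants: 31 3β-(TBSO)-labda-7,13E-dien-15-ol
Product: 32 labda-7,13E-diene-3β,15-diol (5β,9β-H; 10α-CH3)
Conditions: Bu4NF, THF, 60 °C
Reagents that add atoms: none
Why: Fluoride-induced desilylation is run at this stage because the molecule holds no base-sensitive group, so the hindered C3 ether can be heated without risk.

Step 20
Reactants: 32 labda-7,13E-diene-3β,15-diol; 33 (S)-3-methylpentanoic acid
Product: 34 3β-hydroxylabda-7,13E-dien-15-yl (S)-3-methylpentanoate
Conditions: 33 (1.05 equiv), DCC, DMAP (cat.), CH2Cl2, 0 °C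
Reagents that add atoms: (S)-3-methylpentanoic acid (33), CC[C@H](C)CC(=O)O
Why: In this Steglich esterification the primary allylic C15–OH is acylated far faster than the axial C3–OH next to quaternary C4, and the β-stereocentre of the acid cannot racemise.

Step 21
Reactants: 34 3β-hydroxylabda-7,13E-dien-15-yl (S)-3-methylpentanoate; 35 Meldrum's acid
Product: 36 target CNP0234792.1 (3-O-hydrogen malonate 15-O-(S)-3-methylpentanoate)
Conditions: 35 (2 equiv), toluene, 100–110 °C
Reagents that add atoms: Meldrum's acid (35), CC1(C)OC(=O)CC(=O)O1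
Why: Thermal alcoholysis of Meldrum's acid, known even for tert-butanol, opens the dioxanedione at C3–OH and loses acetone to give the free hydrogen malonate directly, without breaking the C3–O bond and under neutral conditions that spare the C15 ester and both alkenes.

## Compound list

1 | (R)-(−)-carvone | CC1=CC[C@H](CC1=O)C(C)=C | starting material
2 | (2R,5R)-dihydrocarvone | C[C@@H]1CC[C@@H](C(C)=C)CC1=O | intermediate
3 | ethyl vinyl ketone (pent-1-en-3-one) | CCC(=O)C=C | starting material
4 | (2R,5R)-2-methyl-2-(3-oxopentyl)-5-(prop-1-en-2-yl)cyclohexanone (chain cis to isopropenyl) | CCC(=O)CC[C@@]1(C)CC[C@@H](C(C)=C)CC1=O | intermediate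
5 | 5-hydroxy-7β-isopropenyl-4,10α-dimethyldecalin-3-one (C4 and C5 configuration of no consequence) | C[C@@]12CCC(=O)C(C)C1(O)C[C@H](C(C)=C)CC2 | intermediate
6 | (−)-10-epi-α-cyperone, (4aR,7R) | CC1=C2C[C@H](C(C)=C)CC[C@]2(C)CCC1=O | intermediate
7 | iodomethane | CI | starting material
8 | lithium C3=C4 enolate of the trans-fused dihydro ketone | C[C@@]12CCC([O-])=C(C)[C@H]1C[C@H](C(C)=C)CC2.[Li+] | intermediate
9 | 7β-isopropenyl-4,4,10α-trimethyl-trans-decalin-3-one | C[C@@]12CCC(=O)C(C)(C)[C@H]1C[C@H](C(C)=C)CC2 | intermediate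
10 | 7β-isopropenyl-4,4,10α-trimethyl-trans-decalin-3β-ol (axial OH) | C[C@@]12CC[C@H](O)C(C)(C)[C@H]1C[C@H](C(C)=C)CC2 | intermediate
11 | TBS ether of 10 | C[C@@]12CC[C@H](O[Si](C)(C)C(C)(C)C)C(C)(C)[C@H]1C[C@H](C(C)=C)CC2 | intermediate
12 | secondary ozonide (3-methyl-1,2,4-trioxolan-3-yl on C7) | C[C@@]12CC[C@H](O[Si](C)(C)C(C)(C)C)C(C)(C)[C@H]1C[C@H](C3(C)OCOO3)CC2 | intermediate
13 | 7β-acetyl-3β-(TBSO)-4,4,10α-trimethyl-trans-decalin | C[C@@]12CC[C@H](O[Si](C)(C)C(C)(C)C)C(C)(C)[C@H]1C[C@H](C(C)=O)CC2 | intermediate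
14 | 3β-(TBSO)-4,4,10α-trimethyl-trans-decalin-7β-yl acetate | C[C@@]12CC[C@H](O[Si](C)(C)C(C)(C)C)C(C)(C)[C@H]1C[C@H](OC(C)=O)CC2 | intermediate
15 | 3β-(TBSO)-4,4,10α-trimethyl-trans-decalin-7β-ol | C[C@@]12CC[C@H](O[Si](C)(C)C(C)(C)C)C(C)(C)[C@H]1C[C@H](O)CC2 | intermediate
16 | 3β-(TBSO)-4,4,10α-trimethyl-trans-decalin-7-one | C[C@@]12CC[C@H](O[Si](C)(C)C(C)(C)C)C(C)(C)[C@H]1CC(=O)CC2 | intermediate
17 | lithium C7=C8 enolate of 16 | C[C@@]12CC[C@H](O[Si](C)(C)C(C)(C)C)C(C)(C)[C@H]1CC([O-])=CC2.[Li+] | intermediate
18 | 3β-(TBSO)-4,4,10α-trimethyl-trans-octal-8-en-7-one | C[C@@]12CC[C@H](O[Si](C)(C)C(C)(C)C)C(C)(C)[C@H]1CC(=O)C=C2 | intermediate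
19 | 8-iodo enone | C[C@@]12CC[C@H](O[Si](C)(C)C(C)(C)C)C(C)(C)[C@H]1CC(=O)C(I)=C2 | intermediate
20 | 8-methyl enone | C[C@@]12CC[C@H](O[Si](C)(C)C(C)(C)C)C(C)(C)[C@H]1CC(=O)C(C)=C2 | intermediate
21 | 7α-allylic alcohol (OH cis to the C10 methyl) | C[C@@]12CC[C@H](O[Si](C)(C)C(C)(C)C)C(C)(C)[C@H]1C[C@@H](O)C(C)=C2 | intermediate
22 | triethyl orthoacetate | CC(OCC)(OCC)OCC | starting material
23 | mixed orthoester of 21 | C[C@@]12CC[C@H](O[Si](C)(C)C(C)(C)C)C(C)(C)[C@H]1C[C@@H](OC(C)(OCC)OCC)C(C)=C2 | intermediate
24 | ketene ethyl acetal of 21 | C[C@@]12CC[C@H](O[Si](C)(C)C(C)(C)C)C(C)(C)[C@H]1C[C@@H](OC(=C)OCC)C(C)=C2 | intermediate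
25 | ethyl 3β-(TBSO)-13,14,15,16-tetranorlabd-7-en-12-oate | C[C@@]12CC[C@H](O[Si](C)(C)C(C)(C)C)C(C)(C)[C@H]1CC=C(C)[C@H]2CC(=O)OCC | intermediate
26 | 3β-(TBSO)-13,14,15,16-tetranorlabd-7-en-12-ol | C[C@@]12CC[C@H](O[Si](C)(C)C(C)(C)C)C(C)(C)[C@H]1CC=C(C)[C@H]2CCO | intermediate
27 | 12-iodo-3β-(TBSO)-13,14,15,16-tetranorlabd-7-ene | C[C@@]12CC[C@H](O[Si](C)(C)C(C)(C)C)C(C)(C)[C@H]1CC=C(C)[C@H]2CCI | intermediate
28 | 3β-(TBSO)-15,16-dinorlabd-7-en-13-yne | C[C@@]12CC[C@H](O[Si](C)(C)C(C)(C)C)C(C)(C)[C@H]1CC=C(C)[C@H]2CCC#C | intermediate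
29 | (E)-C14 dimethylalane | C[C@@]12CC[C@H](O[Si](C)(C)C(C)(C)C)C(C)(C)[C@H]1CC=C(C)[C@H]2CC/C(C)=C/[Al](C)C | intermediate
30 | lithium butyl(dimethyl)alkenylalanate | C[C@@]12CC[C@H](O[Si](C)(C)C(C)(C)C)C(C)(C)[C@H]1CC=C(C)[C@H]2CC/C(C)=C/[Al-](C)(C)CCCC.[Li+] | intermediate
31 | 3β-(TBSO)-labda-7,13E-dien-15-ol | C[C@@]12CC[C@H](O[Si](C)(C)C(C)(C)C)C(C)(C)[C@H]1CC=C(C)[C@H]2CC/C(C)=C/CO | intermediate
32 | labda-7,13E-diene-3β,15-diol (enantio series) | C[C@@]12CC[C@H](O)C(C)(C)[C@H]1CC=C(C)[C@H]2CC/C(C)=C/CO | intermediate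
33 | (S)-3-methylpentanoic acid | CC[C@H](C)CC(=O)O | starting material
34 | 3β-hydroxylabda-7,13E-dien-15-yl (S)-3-methylpentanoate | CC[C@H](C)CC(=O)OC/C=C(\C)CC[C@@H]1C(C)=CC[C@@H]2C(C)(C)[C@@H](O)CC[C@@]12C | intermediate
35 | Meldrum's acid (2,2-dimethyl-1,3-dioxane-4,6-dione) | CC1(C)OC(=O)CC(=O)O1 | starting material
36 | CNP0234792.1 | CC[C@H](C)CC(=O)OC/C=C(\C)CC[C@@H]1C(C)=CC[C@@H]2C(C)(C)[C@@H](OC(=O)CC(=O)O)CC[C@@]12C | target

## Step count and risks

Total step count: 21. Longest linear sequence: 21 steps, from (R)-carvone 1 to 36.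

**Step 14.**
- Risk: the allylic alcohol may ionise and eliminate to a diene under acid at 140 °C. The [3,3] shift may also be slow, because the C7–O bond must swing from pseudoequatorial to pseudoaxial on the face that carries the C10 methyl.
- Fallback: a copper-mediated anti-SN2′ substitution replaces the sigmatropic shift. It sets out from 21.
- Mitsunobu reaction with picolinic acid (PPh3, DIAD, toluene, 0 °C) inverts C7 and gives the 7β-picolinate F3, whose C–O bond is pseudoaxial in the ground state.
- Me3SiC≡CCH2CH2MgBr with CuBr·SMe2 (THF, −40 to 0 °C) then displaces the magnesium-chelated picolinate from the opposite face at C9. This gives the C-silyl alkyne F4, with the C9–C11 bond α and C7=C8 in place.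
- K2CO3 in MeOH removes the alkynyl silyl group, and the route is rejoined at 28.

**Step 2.**
- Risk: facial selectivity in the Michael addition may be incomplete, 3 may polymerise under hydroxide, and the sequence may stall at the ketol.
- Fallback: an auxiliary-reinforced Michael addition replaces the free enolate. It sets out from 2.
- Compound 2 is condensed with (S)-1-phenylethylamine (toluene, cat. TsOH, water separator) to the ketimine F1.
- The more substituted secondary enamine tautomer of F1 adds to 3 (THF, 40 °C) in an aza-ene-type Michael reaction. It reacts on the face left open by the auxiliary, which is the face the ring itself prefers, and gives the imine adduct F2.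
- Aqueous AcOH hydrolysis comes back to the route at diketone 4, now isolated, and NaOMe in MeOH closes it to 6.

**Step 21.**
- Risk: acylation of the hindered axial C3–OH may be slow, so that thermal breakdown of Meldrum's acid and decarboxylation of the half ester to the acetate overtake it.
- Fallback: a protected malonate is installed in two operations. It sets out from 34.
- Compound 34 is acylated with tert-butyl hydrogen malonate (DCC, DMAP, CH2Cl2, 0 °C to rt). The ketene-like activated species accepts hindered alcohols and gives the mixed tert-butyl malonate F5.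
- TMSOTf with 2,6-lutidine (CH2Cl2, 0 °C) cleaves the tert-butyl ester under buffered conditions to the trimethylsilyl malonate F6.
- F6 is hydrolysed on aqueous work-up, and the route is rejoined at 36.

## Further compounds

F1 | step 2 | (S)-1-phenylethylamine ketimine of dihydrocarvone | C[C@@H]1CC[C@@H](C(C)=C)CC1=N[C@@H](C)c1ccccc1
F2 | step 2 | (S)-1-phenylethylamine ketimine of diketone 4 | CCC(=O)CC[C@@]1(C)CC[C@@H](C(C)=C)CC1=N[C@@H](C)c1ccccc1
F3 | step 14 | 3β-(TBSO)-4,4,8,10α-tetramethyl-trans-octal-8-en-7β-yl picolinate | C[C@@]12CC[C@H](O[Si](C)(C)C(C)(C)C)C(C)(C)[C@H]1C[C@H](OC(=O)c3ccccn3)C(C)=C2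
F4 | step 14 | 14-trimethylsilyl-3β-(TBSO)-15,16-dinorlabd-7-en-13-yne | C[C@@]12CC[C@H](O[Si](C)(C)C(C)(C)C)C(C)(C)[C@H]1CC=C(C)[C@H]2CCC#C[Si](C)(C)C
F5 | step 21 | 3-O-(tert-butyl malonate) of 34 | CC[C@H](C)CC(=O)OC/C=C(\C)CC[C@@H]1C(C)=CC[C@@H]2C(C)(C)[C@@H](OC(=O)CC(=O)OC(C)(C)C)CC[C@@]12C
F6 | step 21 | 3-O-(trimethylsilyl malonate) of 34 | CC[C@H](C)CC(=O)OC/C=C(\C)CC[C@@H]1C(C)=CC[C@@H]2C(C)(C)[C@@H](OC(=O)CC(=O)O[Si](C)(C)C)CC[C@@]12C
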